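All runs are calculated for an exercise; scatter was added.

The vessel stayed closed, stirred and isothermal, and the average length of a chain (the number-average degree of polymerisation) was by definition monomer in chains divided by chains begun.

| flask | free monomer | pre-initiator | remark | time |
|---|---|---|---|---|
| violet | 0.85 M | 7.5 mM | run made earlier |  |
| blue | 1.2 M | 7.5 mM | run made earlier |  |
| Thursday's | 1.5 M | 7.5 mM |  | 2.5 h |
| Wednesday's | 1.0 M | 7.5 mM |  | 2.5 h |

- violet (time / h: monomer in chains / %, free monomer / %): 0.133: 0.2, 99.6; 0.417: 1.2, 99.9; 0.667: 1.4, 97.9; 1.00: 3.9, 96.2; 1.50: 10.3, 90.6; 2.00: 15.1, 84.7; 2.50: 21.0, 78.4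
- blue (time / h: monomer in chains / %, free monomer / %): 0.200: 0, 99.9; 0.333: 0.1, 98.3; 0.500: 1.7, 98.3; 0.667: 1.6, 97.7; 1.00: 4.3, 95.6; 1.50: 10.5, 90.2; 2.50: 21.5, 78.5

(each reading ± 0.5 percentage points)

- which of the two ends with the longer chains by the average number of monomer units in a chain (chains begun, living or dead) ("neither" if they lie within 10%) (Thursday's / Wednesday's / neither)
- average number of monomer units in a chain (chains begun, living or dead) at the end, Thursday's
- average number of monomer units in a chain (chains begun, living or dead) at the end, Wednesday's

- the average divides the monomer in chains by the number of chains begun, living and dead together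
- the earlier runs do not show the number of chains; that part of a forecast is a guess

The violet and blue runs read 21.0% and 21.5% in chains at 2.50 h, despite their different charges, so I carried the mean, 21.2%, to both new flasks. My reckoning used one quantity, the full-charge length: free monomer charged divided by pre-initiator charged. It came straight from the charges, as 200 for Thursday's and 133 for Wednesday's.

In one extreme, every pre-initiator had begun one chain. Full-charge length times the share in chains then gave 42.5 for Thursday's and 28.3 for Wednesday's, both floors if a pre-initiator begins at most one chain. In the other extreme, chains were still starting steadily, and the first-order slope would rise with time, by a factor of 1.60 between my two windows. The violet run read 0.120 h⁻¹, then 0.145 h⁻¹, a ratio of 1.21 with its scatter. I judged that over 0.5 of the pre-initiator had begun chains, which capped the lengths at 85.0 and 56.7. With equal shares, Thursday's chains came out longer than Wednesday's by 1.50 times.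

The forecast said Thursday's, with 52 and 35, inside my bounds: “Incomplete activation would raise both”.

    pre-initiator → initiator (k = 0.0149 min⁻¹)
    initiator → spent initiator (k = 1.02 × 10⁻⁵ min⁻¹)
    free monomer + living end → monomer in chains + living end, rate k3*[living end]*[free monomer] (k = 0.410 L mol⁻¹ min⁻¹)
    free monomer + initiator → living end + monomer in chains (k = 0.0790 L mol⁻¹ min⁻¹)

The flasks gave Thursday's, with 52.0 and 34.0. Thursday's full-charge length times its 22.7% in chains gives 45.4, so chains begun stood at 87.3% of the pre-initiator charged. Read at 2.26 h or 2.74 h, Thursday's length has moved by 5.20. Left until 6.0 h, Thursday's flask held 58.4% in chains and 0.468% of its pre-initiator; the same product gives 117, and the flask gave 118.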